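**Plan**

- Enabling feature: in the tetralin (C1 aryl-bearing, C2 and C3 hydroxymethyl-bearing, C4 methylene, C4a/C8a ring fusion), C1 is a single sp3 carbon joined to the pendant syringyl ring, to C8a of ring A and to C2. It can therefore enter as the carbene carbon of an aryl aldehyde hydrazone.
- Retrosynthesis: C1–C8a and C1–C2 are cut together, which opens ring B to an aryl iodide carrying a malonate plus the tosylhydrazone of O-benzylsyringaldehyde. Then C2–C3 is cut (bromomalonate plus a 3-arylpropanal), and the two-carbon chain is cut back to O-benzylsyringaldehyde.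
- Forward: benzylated syringaldehyde serves both halves. Chain extension, α-malonylation, O-benzylation and ring iodination give the cyclisation substrate; ring B (the only ring formed) closes in the palladium step; one ester is removed, C2 is equilibrated, the ester is reduced and the benzyl groups are cleaved.
- Stereochemistry: C3 (R) comes from the imidazolidinone-catalysed photoredox α-alkylation. C1 (S) is set in the ring closure by the enantiopure ligand on palladium acting on the chair fixed by C3. C2 (R) is set by base equilibration to the 1,2-trans/2,3-trans ester.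

Key step: step 8

Assumption: the antipode of the imidazolidinone catalyst (step 5) that gives the R aldehyde and the antipode of the phosphine ligand (step 8) that gives 1S are used; both antipodes of each are accessible.

Step 1
Reactants: 1 syringaldehyde
Product: 2 4-(benzyloxy)-3,5-dimethoxybenzaldehyde
Conditions: BnBr, K2CO3, DMF, 60 °C
Reagents that add atoms: benzyl bromide, BrCc1ccccc1
Why: Williamson ether synthesis on the phenoxide, to which the aldehyde is inert.

Step 2
Reactants: 2 4-(benzyloxy)-3,5-dimethoxybenzaldehyde; 3 p-toluenesulfonyl hydrazide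
Product: 4 (E)-N'-[4-(benzyloxy)-3,5-dimethoxybenzylidene]-4-methylbenzenesulfonohydrazide
Conditions: MeOH, 50 °C
Reagents that add atoms: none
Why: Hydrazone condensation should give the crystalline E tosylhydrazone, the bench-stable precursor of the aryl diazomethane.

Step 3
Reactants: 2 4-(benzyloxy)-3,5-dimethoxybenzaldehyde; 5 (triphenylphosphoranylidene)acetaldehyde
Product: 6 (E)-3-[4-(benzyloxy)-3,5-dimethoxyphenyl]prop-2-enal
Conditions: toluene, 90 °C, slight excess of 2
Reagents that add atoms: none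
Why: Wittig olefination with the stabilised formyl ylide should give the E enal, the excess of 2 limiting a second homologation of the product.

Step 4
Reactants: 6 (E)-3-[4-(benzyloxy)-3,5-dimethoxyphenyl]prop-2-enal
Product: 7 3-[4-(benzyloxy)-3,5-dimethoxyphenyl]propanal
Conditions: Hantzsch ester (1.1 equiv), dibenzylammonium trifluoroacetate (10 mol%), THF, rt
Reagents that add atoms: none
Why: Iminium-catalysed transfer hydrogenation from the dihydropyridine (organocatalytic conjugate reduction) reduces only the conjugated C=C bond and leaves the aldehyde and the benzyl ether untouched.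

Step 5
Reactants: 7 3-[4-(benzyloxy)-3,5-dimethoxyphenyl]propanal; 8 dimethyl 2-bromomalonate
Product: 9 dimethyl 2-[(2R)-1-[4-(benzyloxy)-3,5-dimethoxyphenyl]-3-oxopropan-2-yl]propanedioate
Conditions: Ru(bpy)3Cl2 (0.5 mol%), trans-2-tert-butyl-3,5-dimethylimidazolidin-4-one·TfOH (20 mol%), 2,6-lutidine (2 equiv), DMF, blue LEDs, rt
Reagents that add atoms: none
Why: Merged enamine/photoredox asymmetric α-alkylation of an aldehyde, for which hydrocinnamaldehydes are standard substrates: the malonyl radical formed by one-electron reduction of 8 adds to the unshielded face of the chiral enamine of 7, which sets the future C3 as R.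

Step 6
Reactants: 9 dimethyl 2-[(2R)-1-[4-(benzyloxy)-3,5-dimethoxyphenyl]-3-oxopropan-2-yl]propanedioate
Product: 10 dimethyl 2-[(2R)-1-(benzyloxy)-3-[4-(benzyloxy)-3,5-dimethoxyphenyl]propan-2-yl]propanedioate
Conditions: BnOSiMe3 (1.5 equiv), Et3SiH (1.5 equiv), TMSOTf (10 mol%), CH2Cl2, −78 °C
Reagents that add atoms: benzyloxytrimethylsilane, C[Si](C)(C)OCc1ccccc1
Why: Lewis-acid-catalysed reductive etherification: the oxocarbenium ion formed from the aldehyde and the benzyl silyl ether is reduced by the silane at low temperature, so no alkoxide is present and the γ-hydroxy malonate that would lactonise is bypassed, with C3 retained.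

Step 7
Reactants: 10 dimethyl 2-[(2R)-1-(benzyloxy)-3-[4-(benzyloxy)-3,5-dimethoxyphenyl]propan-2-yl]propanedioate
Product: 11 dimethyl 2-[(2R)-1-(benzyloxy)-3-[4-(benzyloxy)-2-iodo-3,5-dimethoxyphenyl]propan-2-yl]propanedioate
Conditions: NIS (1.05 equiv), TFA (10 mol%), MeCN, 0 °C to rt, dark
Reagents that add atoms: N-iodosuccinimide, O=C1CCC(=O)N1I
Why: Electrophilic aromatic iodination occurs at one of the two equivalent positions ortho to the benzylic carbon (each ortho and para to a methoxy group), while the plain benzyl rings and the malonate are inert.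

Step 8
Reactants: 11 dimethyl 2-[(2R)-1-(benzyloxy)-3-[4-(benzyloxy)-2-iodo-3,5-dimethoxyphenyl]propan-2-yl]propanedioate; 4 (E)-N'-[4-(benzyloxy)-3,5-dimethoxybenzylidene]-4-methylbenzenesulfonohydrazide
Product: 13 dimethyl (1S,3R)-7-(benzyloxy)-1-[4-(benzyloxy)-3,5-dimethoxyphenyl]-3-[(benzyloxy)methyl]-6,8-dimethoxy-3,4-dihydronaphthalene-2,2(1H)-dicarboxylate, via aryldiazomethane 12 (not isolated)
Conditions: Pd2(dba)3 (5 mol%), enantiopure sulfinamide–phosphine ligand (Sadphos type, 12 mol%), Cs2CO3 (3 equiv), 1,4-dioxane, 85 °C, 4 added over several hours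
Reagents that add atoms: none
Why: Cs2CO3 converts 4 into diazoalkane 12 (Bamford–Stevens), Pd(0) inserts into the C8a–I bond of 11, the arylpalladium iodide takes up 12 as a palladium carbene, and 1,1-migratory insertion of the ring-A aryl forms C1–C8a and a diarylmethyl palladium that has no β-hydrogen and rests as an η3-benzyl complex. The tethered caesium malonate then alkylates C1 anti to palladium and releases Pd(0); this closes ring B by a 6-exo-tet-type displacement through a chair-like array with the C3 benzyloxymethyl group equatorial, and forms C1–C2. The closest known reaction type is the carbenylative cyclisation of aryl halides bearing a stabilised carbon nucleophile with N-tosylhydrazones. The iodide is chosen so that oxidative addition at the hindered, electron-rich, di-ortho-substituted carbon proceeds without a ligand that would promote direct malonate arylation to an indane, and slow addition of 4 keeps 12 dilute so that azine and stilbene formation stay minor. C1 is the only new stereocentre and must be S (aryl cis to the C3 substituent); because the peri 8-methoxy group and the gem-diester may bias the substrate toward a pseudo-axial aryl (1,3-trans), its configuration is assigned to the enantiopure ligand (catalyst control over the diarylmethyl palladium), with the resident 3R centre defining the chair. C3 is not touched.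

Step 9
Reactants: 13 dimethyl (1S,3R)-7-(benzyloxy)-1-[4-(benzyloxy)-3,5-dimethoxyphenyl]-3-[(benzyloxy)methyl]-6,8-dimethoxy-3,4-dihydronaphthalene-2,2(1H)-dicarboxylate
Product: 14 methyl (1S,3R)-7-(benzyloxy)-1-[4-(benzyloxy)-3,5-dimethoxyphenyl]-3-[(benzyloxy)methyl]-6,8-dimethoxy-1,2,3,4-tetrahydronaphthalene-2-carboxylate (mixture of C2 epimers)
Conditions: LiCl (3 equiv), H2O (2 equiv), DMSO, 150 °C
Reagents that add atoms: none
Why: Krapcho demethoxycarbonylation: chloride attacks one ester methyl group, the carboxylate loses CO2 and water protonates the ester enolate, so C1 and C3 are unaffected and C2 should form as an epimer mixture.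

Step 10
Reactants: 14 methyl (1S,3R)-7-(benzyloxy)-1-[4-(benzyloxy)-3,5-dimethoxyphenyl]-3-[(benzyloxy)methyl]-6,8-dimethoxy-1,2,3,4-tetrahydronaphthalene-2-carboxylate (mixture of C2 epimers)
Product: 15 methyl (1S,2R,3R)-7-(benzyloxy)-1-[4-(benzyloxy)-3,5-dimethoxyphenyl]-3-[(benzyloxy)methyl]-6,8-dimethoxy-1,2,3,4-tetrahydronaphthalene-2-carboxylate
Conditions: NaOMe (0.3 equiv), MeOH, 50 °C
Reagents that add atoms: none
Why: Base-mediated epimerisation α to the ester (thermodynamic control): with the C1 aryl and the C3 substituent fixed cis, the ester should settle trans to both neighbours, and any residual cis isomer can be resubmitted.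

Step 11
Reactants: 15 methyl (1S,2R,3R)-7-(benzyloxy)-1-[4-(benzyloxy)-3,5-dimethoxyphenyl]-3-[(benzyloxy)methyl]-6,8-dimethoxy-1,2,3,4-tetrahydronaphthalene-2-carboxylate
Product: 16 [(1S,2R,3R)-7-(benzyloxy)-1-[4-(benzyloxy)-3,5-dimethoxyphenyl]-3-[(benzyloxy)methyl]-6,8-dimethoxy-1,2,3,4-tetrahydronaphthalen-2-yl]methanol
Conditions: LiAlH4, THF, 0 °C
Reagents that add atoms: none
Why: Hydride reduction of the ester to the primary alcohol, run cold so that reduction outpaces any alkoxide-induced epimerisation at C2, with the benzyl ethers inert.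

Step 12
Reactants: 16 [(1S,2R,3R)-7-(benzyloxy)-1-[4-(benzyloxy)-3,5-dimethoxyphenyl]-3-[(benzyloxy)methyl]-6,8-dimethoxy-1,2,3,4-tetrahydronaphthalen-2-yl]methanol
Product: 17 4-[(1S,2R,3R)-7-hydroxy-2,3-bis(hydroxymethyl)-6,8-dimethoxy-1,2,3,4-tetrahydronaphthalen-1-yl]-2,6-dimethoxyphenol
Conditions: H2 (1 atm), 10% Pd/C, EtOAc/MeOH, rt
Reagents that add atoms: none
Why: Catalytic hydrogenolysis cleaves the two aryl benzyl ethers and the alkyl benzyl ether, while the aryl methyl ethers and the diarylmethine carbon are stable at ambient pressure.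

**Compound list**

1 | syringaldehyde (4-hydroxy-3,5-dimethoxybenzaldehyde) | COc1cc(C=O)cc(OC)c1O | starting material
2 | 4-(benzyloxy)-3,5-dimethoxybenzaldehyde | COc1cc(C=O)cc(OC)c1OCc1ccccc1 | intermediate
3 | p-toluenesulfonyl hydrazide | Cc1ccc(cc1)S(=O)(=O)NN | starting material
4 | (E)-N'-[4-(benzyloxy)-3,5-dimethoxybenzylidene]-4-methylbenzenesulfonohydrazide | COc1cc(/C=N/NS(=O)(=O)c2ccc(C)cc2)cc(OC)c1OCc1ccccc1 | intermediate
5 | (triphenylphosphoranylidene)acetaldehyde | O=CC=P(c1ccccc1)(c1ccccc1)c1ccccc1 | starting material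
6 | (E)-3-[4-(benzyloxy)-3,5-dimethoxyphenyl]prop-2-enal | COc1cc(/C=C/C=O)cc(OC)c1OCc1ccccc1 | intermediate
7 | 3-[4-(benzyloxy)-3,5-dimethoxyphenyl]propanal | COc1cc(CCC=O)cc(OC)c1OCc1ccccc1 | intermediate
8 | dimethyl 2-bromomalonate | COC(=O)C(Br)C(=O)OC | starting material
9 | dimethyl 2-[(2R)-1-[4-(benzyloxy)-3,5-dimethoxyphenyl]-3-oxopropan-2-yl]propanedioate | COC(=O)C(C(=O)OC)[C@H](C=O)Cc1cc(OC)c(OCc2ccccc2)c(OC)c1 | intermediate
10 | dimethyl 2-[(2R)-1-(benzyloxy)-3-[4-(benzyloxy)-3,5-dimethoxyphenyl]propan-2-yl]propanedioate | COC(=O)C(C(=O)OC)[C@H](COCc1ccccc1)Cc1cc(OC)c(OCc2ccccc2)c(OC)c1 | intermediate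
11 | dimethyl 2-[(2R)-1-(benzyloxy)-3-[4-(benzyloxy)-2-iodo-3,5-dimethoxyphenyl]propan-2-yl]propanedioate | COC(=O)C(C(=O)OC)[C@H](COCc1ccccc1)Cc1cc(OC)c(OCc2ccccc2)c(OC)c1I | intermediate
12 | 2-(benzyloxy)-5-(diazomethyl)-1,3-dimethoxybenzene (not isolated) | COc1cc(C=[N+]=[N-])cc(OC)c1OCc1ccccc1 | intermediate
13 | dimethyl (1S,3R)-7-(benzyloxy)-1-[4-(benzyloxy)-3,5-dimethoxyphenyl]-3-[(benzyloxy)methyl]-6,8-dimethoxy-3,4-dihydronaphthalene-2,2(1H)-dicarboxylate | COc1cc([C@H]2c3c(cc(OC)c(OCc4ccccc4)c3OC)C[C@@H](COCc3ccccc3)C2(C(=O)OC)C(=O)OC)cc(OC)c1OCc1ccccc1 | intermediate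
14 | methyl (1S,3R)-7-(benzyloxy)-1-[4-(benzyloxy)-3,5-dimethoxyphenyl]-3-[(benzyloxy)methyl]-6,8-dimethoxy-1,2,3,4-tetrahydronaphthalene-2-carboxylate, C2 epimers | COc1cc([C@H]2c3c(cc(OC)c(OCc4ccccc4)c3OC)C[C@@H](COCc3ccccc3)C2C(=O)OC)cc(OC)c1OCc1ccccc1 | intermediate
15 | methyl (1S,2R,3R)-7-(benzyloxy)-1-[4-(benzyloxy)-3,5-dimethoxyphenyl]-3-[(benzyloxy)methyl]-6,8-dimethoxy-1,2,3,4-tetrahydronaphthalene-2-carboxylate | COc1cc([C@H]2c3c(cc(OC)c(OCc4ccccc4)c3OC)C[C@@H](COCc3ccccc3)[C@@H]2C(=O)OC)cc(OC)c1OCc1ccccc1 | intermediate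
16 | [(1S,2R,3R)-7-(benzyloxy)-1-[4-(benzyloxy)-3,5-dimethoxyphenyl]-3-[(benzyloxy)methyl]-6,8-dimethoxy-1,2,3,4-tetrahydronaphthalen-2-yl]methanol | COc1cc([C@H]2c3c(cc(OC)c(OCc4ccccc4)c3OC)C[C@@H](COCc3ccccc3)[C@@H]2CO)cc(OC)c1OCc1ccccc1 | intermediate
17 | 4-[(1S,2R,3R)-7-hydroxy-2,3-bis(hydroxymethyl)-6,8-dimethoxy-1,2,3,4-tetrahydronaphthalen-1-yl]-2,6-dimethoxyphenol | COc1cc([C@H]2c3c(cc(OC)c(O)c3OC)C[C@@H](CO)[C@@H]2CO)cc(OC)c1O | target

**Step count**

Total: 12 steps. Longest linear sequence: 11 steps (steps 1 and 3 to 12); step 2 is the one-step branch to the hydrazone.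

**Steps most likely to fail**

Step 8. The facial selectivity at C1 may be poor: the peri methoxy group and the axial ester can steer the pendant aryl trans to the C3 substituent against the ligand. Direct malonate arylation or loss of the diazoalkane to azine may also compete with carbene capture. The fallback sets out from 9 and returns at 17, forming C1–C8a last by the classical cationic closure in which the aryl group is known to settle trans to the C2 substituent.
- Reduction of 9 with NaBH4 in MeOH and lactonisation on mildly acidic work-up should give methyl (4R)-4-{[4-(benzyloxy)-3,5-dimethoxyphenyl]methyl}-2-oxooxolane-3-carboxylate F1.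
- Krapcho demethoxycarbonylation (LiCl, wet DMSO) should give (4R)-4-{[4-(benzyloxy)-3,5-dimethoxyphenyl]methyl}oxolan-2-one F2.
- The lithium enolate (LDA, THF, −78 °C) should add to aldehyde 2 anti to the benzylic substituent to give (3S,4R)-4-{[4-(benzyloxy)-3,5-dimethoxyphenyl]methyl}-3-{[4-(benzyloxy)-3,5-dimethoxyphenyl](hydroxy)methyl}oxolan-2-one F3 (carbinol epimers).
- TFA in CH2Cl2 at 0 °C ionises the benzylic alcohol, and Friedel–Crafts closure onto ring A should give the trans-fused γ-lactone of (1S,2R,3R)-7-(benzyloxy)-1-[4-(benzyloxy)-3,5-dimethoxyphenyl]-3-(hydroxymethyl)-6,8-dimethoxy-1,2,3,4-tetrahydronaphthalene-2-carboxylic acid F4.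
- LiAlH4 should open it to [(1S,2R,3R)-7-(benzyloxy)-1-[4-(benzyloxy)-3,5-dimethoxyphenyl]-6,8-dimethoxy-1,2,3,4-tetrahydronaphthalene-2,3-diyl]dimethanol F5, and hydrogenolysis over Pd/C gives 17.
- Partial loss of an aryl benzyl group in TFA would be harmless, since all are removed at the end.

Step 6. The oxocarbenium ion may lose its α-proton (erosion of the C3 configuration) or be attacked by the electron-rich ring to give an indane before the silane reduces it. The fallback sets out from 9 and returns at 10 and avoids a cationic intermediate. BH3·THF at −78 to −20 °C reduces the aldehyde but not the esters and, after neutral work-up, should give dimethyl 2-[(2R)-1-[4-(benzyloxy)-3,5-dimethoxyphenyl]-3-hydroxypropan-2-yl]propanedioate F6. This is benzylated at once under neutral conditions with 2-benzyloxy-1-methylpyridinium triflate and MgO in trifluorotoluene to give 10.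

Step 9. At 150 °C the doubly benzylic C1–C2 bond next to the malonate may ionise (ring opening), and chloride may attack a benzyl ether. The fallback sets out from 13 and returns at 14 by the hydrolytic malonic ester sequence at lower temperature. KOH in aqueous EtOH/THF at reflux should give (1S,3R)-7-(benzyloxy)-1-[4-(benzyloxy)-3,5-dimethoxyphenyl]-3-[(benzyloxy)methyl]-6,8-dimethoxy-3,4-dihydronaphthalene-2,2(1H)-dicarboxylic acid F7. Warming in pyridine should decarboxylate it to (1S,3R)-7-(benzyloxy)-1-[4-(benzyloxy)-3,5-dimethoxyphenyl]-3-[(benzyloxy)methyl]-6,8-dimethoxy-1,2,3,4-tetrahydronaphthalene-2-carboxylic acid F8 (C2 epimers). MeI and K2CO3 in DMF give 14.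

**Further compounds**

F1 | step 8 | methyl (4R)-4-{[4-(benzyloxy)-3,5-dimethoxyphenyl]methyl}-2-oxooxolane-3-carboxylate | COC(=O)C1C(=O)OC[C@@H]1Cc1cc(OC)c(OCc2ccccc2)c(OC)c1
F2 | step 8 | (4R)-4-{[4-(benzyloxy)-3,5-dimethoxyphenyl]methyl}oxolan-2-one | O=C1C[C@@H](Cc2cc(OC)c(OCc3ccccc3)c(OC)c2)CO1
F3 | step 8 | (3S,4R)-4-{[4-(benzyloxy)-3,5-dimethoxyphenyl]methyl}-3-{[4-(benzyloxy)-3,5-dimethoxyphenyl](hydroxy)methyl}oxolan-2-one | O=C1OC[C@H](Cc2cc(OC)c(OCc3ccccc3)c(OC)c2)[C@H]1C(O)c1cc(OC)c(OCc2ccccc2)c(OC)c1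
F4 | step 8 | γ-lactone of (1S,2R,3R)-7-(benzyloxy)-1-[4-(benzyloxy)-3,5-dimethoxyphenyl]-3-(hydroxymethyl)-6,8-dimethoxy-1,2,3,4-tetrahydronaphthalene-2-carboxylic acid | COc1cc([C@H]2c3c(cc(OC)c(OCc4ccccc4)c3OC)C[C@H]3COC(=O)[C@H]23)cc(OC)c1OCc1ccccc1
F5 | step 8 | [(1S,2R,3R)-7-(benzyloxy)-1-[4-(benzyloxy)-3,5-dimethoxyphenyl]-6,8-dimethoxy-1,2,3,4-tetrahydronaphthalene-2,3-diyl]dimethanol | COc1cc([C@H]2c3c(cc(OC)c(OCc4ccccc4)c3OC)C[C@@H](CO)[C@@H]2CO)cc(OC)c1OCc1ccccc1
F6 | step 6 | dimethyl 2-[(2R)-1-[4-(benzyloxy)-3,5-dimethoxyphenyl]-3-hydroxypropan-2-yl]propanedioate | COC(=O)C(C(=O)OC)[C@H](CO)Cc1cc(OC)c(OCc2ccccc2)c(OC)c1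
F7 | step 9 | (1S,3R)-7-(benzyloxy)-1-[4-(benzyloxy)-3,5-dimethoxyphenyl]-3-[(benzyloxy)methyl]-6,8-dimethoxy-3,4-dihydronaphthalene-2,2(1H)-dicarboxylic acid | COc1cc([C@H]2c3c(cc(OC)c(OCc4ccccc4)c3OC)C[C@@H](COCc3ccccc3)C2(C(=O)O)C(=O)O)cc(OC)c1OCc1ccccc1
F8 | step 9 | (1S,3R)-7-(benzyloxy)-1-[4-(benzyloxy)-3,5-dimethoxyphenyl]-3-[(benzyloxy)methyl]-6,8-dimethoxy-1,2,3,4-tetrahydronaphthalene-2-carboxylic acid, C2 epimers | COc1cc([C@H]2c3c(cc(OC)c(OCc4ccccc4)c3OC)C[C@@H](COCc3ccccc3)C2C(=O)O)cc(OC)c1OCc1ccccc1
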